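## Structural features

The target is a trans-fused octahydronaphthalene. Ring A is C1–C2–C3–C4–C5–C10 and ring B is C5–C6–C7=C8–C9–C10; β denotes the face of the C10 methyl group. Ring B carries the C12 methyl ester on C8, conjugated with C7=C8, and an equatorial 9β-formyl group (C11). Ring A carries an axial 1α-hydroxyl, an equatorial 3β-chlorine and a quaternary C4 with a β-methyl and an α-(E)-4-hydroxy-4-methylpent-2-enyl chain. There are six stereocentres: C9, C10, C5, C4 and C3 are contiguous and C1 is attached to C10; C10 and C4 are quaternary and each lies between two other stereocentres. Several groups are fragile. The C9 aldehyde can epimerise or pull the alkene into conjugation, the 1,3-chlorohydrin can close to an oxetane or eliminate under base, the tertiary allylic alcohol can ionise under acid, and a free C11 hydroxyl next to the C12 ester can close to a butenolide. The real difficulty is the secondary chloride at C3, which is neopentyl and therefore closed to ordinary SN2 chemistry, together with the two quaternary carbons. The key step exploits ring B: C4 and C1 are trans on C5 and C10, C11 is cis to the C10 methyl, and the alkene sits at C7=C8. This is the endo [4+2] pattern of an (E)-trisubstituted acyl/ester alkene (C5=C10) and a 2-silyloxydiene (C6=C7–C8=C9) whose enol oxygen marks C8.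

## Logic of the disconnections

28 to 27: no skeletal bond is cut; the C11 aldehyde is taken back to the primary alcohol. The formyl group is the most labile function and is made last. The forward step must oxidise a primary alcohol beside a secondary and a tertiary one without base.

27 to 26: the three O–Si bonds (O1, O11, side-chain oxygen) are cut. One fluoride step frees all hydroxyls. It must not let O11 close onto the C12 ester.

26 to 25: the C8–C12 bond is cut, the ester coming from the C7=C8 enol triflate by carbonylation. Introducing the ester this late means the C1 ester of 10 is the only ester present when it is reduced in step 10. The palladium step must leave the alkyl chloride alone.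

25 to 21 (through 24, 23, 22): the C3–Cl bond is traced to a C3–O bond and then to the C3 ketone. Substitution at neopentyl C3 is not viable, so the chloride is planned as the capture of a C3 radical. This leaves a ketone at C3, which is what the C4 alkylation needs. The forward step needs chlorine transfer to the β-face.

21 to 18 (through 20, 19): the C1–O bond is cut, leaving the C1=C2 enone. Conjugate addition anti to the C10 methyl is the classical way to a 1α-substituent, so C1 is set on the ring.

18 to 17: the side-chain C=C bond is cut by cross-metathesis, reducing the side chain to an allyl group. An (E)-selective coupling is required.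

17 to 16: the C4–CH2 bond is cut. The quaternary centre C4 is made by enolate alkylation on the rigid bicycle, where the angular methyl directs the electrophile to the α-face. The precursor has only a CH(CH3) at C4, whose configuration is irrelevant.

16 to 15: the C1=C2 bond is cut (aldol condensation), which opens ring A and leaves a ring B compound with a 1,5-keto aldehyde. Only the C2 enol can close a six-membered ring.

15 to 10 (through 14, 13, 12, 11): the C3–C4 bond is cut as the C3=C4 alkene of 11, made by Wittig reaction at the acetyl carbon of 10. That carbon is C4 and already carries the C4 methyl, so one olefination brings in C3 and C2. Hydroboration moves the oxygen to C3, the C1 ester is reduced, and the enol silane is exchanged for the triflate. These steps demand chemoselectivity between the electron-rich alkene and the enol triflate.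

10 to 3 + 9: the C9–C10 and C5–C6 bonds are cut (Diels–Alder). Ring B, C5, C9 and C10 arise together, and both components are small and achiral. The forward step needs C9-to-C10 regiochemistry, ketone-endo selectivity and one enantioface. In 9 a triisopropylsilyl enol ether and a tert-butyldiphenylsilyl ether replace more acid-labile or more Lewis-basic groups, so that both survive the strongly acidic catalyst.

3 to 1 + 2: the C5=C10 alkene is cut (Wittig). The (E)-geometry is required because it becomes the trans ring fusion.

9 to 4 (through 8, 7, 6, 5): the enol O–Si bond, the C7–C8 bond (vinyl Grignard addition) and the O11–Si bond are cut, leading to a symmetrical diol. The enolisation must give the (Z)-dienol ether.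

## Other disconnections considered

Alternative 1: The cut is through C4–C5 and C9–C10, which unravels both rings into the acyclic (E)-alkenyl β-keto ester A1 carrying the C1 acetate, the C3 chlorine and a tertiary C4 carbinol. In the forward step SnCl4 would ionise the C4 hydroxyl of A1 with help from the C3 chlorine. The bridged chloronium ion would be opened at C4 by the C5=C10 alkene, and the C10 cation would be trapped by the β-keto ester enol to give the trans-decalin A2.
- In favour: two rings, both quaternary centres and four stereocentres would arise in one step. The neopentyl C3–Cl bond is never made by substitution, because the chlorine is carried in and only transferred. On this point and on ring-forming economy the alternative is better than the chosen plan, which spends five steps (16–20) on turning the enone into the chloride.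
- Against: A1 needs three acyclic stereocentres (C1, C3, C4) made separately in enantiopure form. Its C1 acetate is allylic to the alkene that must act as nucleophile, so it deactivates that alkene and may itself ionise. An open tertiary cation in place of the chloronium ion would erase C4. The allyl group is a second π-nucleophile.
- Ring B after cyclisation: A2 has the wrong oxidation pattern. The C9 ester must come down to the aldehyde level and the C8 ketone must become the C7=C8 ester, although a β-keto ester enolises towards C9. The chosen cycloaddition delivers C11, the C8 oxygen and the alkene position already differentiated, and is the better plan there.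
- Comparison: the alternative is a cationic cascade with several exits; the chosen step is a concerted cycloaddition whose relative stereochemistry follows from alkene geometry but whose absolute sense depends on a catalyst. Once A1 and the ring B corrections are counted, the step totals should be similar.

Alternative 2: The cut is through C9–C10 and C7–C8 with O1 as a temporary tether. Ring A is made first as the vinylcyclohexene A3, whose C1 oxygen is esterified with monomethyl acetylenedicarboxylate. On heating, the C10=C5–C6=C7 diene of A3 would add across C9≡C8 to give the tricyclic lactone A4.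
- In favour: the tether fixes the regiochemistry and forces the new quaternary C10 cis to O1, so neither a chiral catalyst nor an electronic bias is needed. On these two points it is the safer plan. C11 and C12 arrive on the right carbons, C12 already as the methyl ester. In bonds formed per key step it is equal to the chosen plan.
- Against: A4 is a 1,4-cyclohexadiene, so C5 and C9 are still sp2. C5 would need a face-selective reduction of C5=C6, and C9 a shift of C8=C9 to C7=C8 with controlled protonation. The lactone holds C11 on the α-face, the wrong side for the 9β-formyl group, so a later epimerisation must be relied on. The lactone carbonyl must be reduced beside a methyl ester. The C3 silyl ether of A4 is α, so the chloride would need an SN2 inversion at a neopentyl carbon. The ester tether and the fully substituted diene terminus should also make the cycloaddition slow.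
- Comparison: the chosen plan sets C5, C9, C10 and the alkene position in the key step, whereas this one leaves them open. It should be longer, because A3 with its C1, C3 and C4 stereocentres needs its own enantioselective synthesis.

Alternative 3: The cut is through C1–C2 and C3–Cl. The precursor is the ring B aldehyde A5 with a vinyl group (C3=C2) and an ethoxycarbonylmethyl group on quaternary C4. SnCl4 would activate the C1 aldehyde of A5, the terminal vinyl carbon C2 would attack it in a chair-like closure, and chloride would capture the C3 cation to give the chlorohydrin A6.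
- In favour: the C1 carbinol and the C3 chloride are made together, with no substitution at a neopentyl carbon. This is better than the chosen plan in ring A step economy (one step against steps 13–20) and in the directness of C–Cl bond formation. A5 would itself come from a ring B cycloadduct of the kind of 10, so on ring B and on enantiocontrol the two plans are equal.
- Against: C4 must be quaternary and stereodefined before ring A exists, by an acyclic process next to C5 that has only allylic-strain control. The chosen plan alkylates C4 on a rigid bicycle. The secondary C3 cation lies next to quaternary C4, so 1,2-shift and elimination compete with chloride capture. The 1α/3β relation needs the complexed oxygen axial and external chloride equatorial, whereas delivery from the tin alkoxide would give the 1,3-cis isomer. The side chain must still be built from the ester.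
- Comparison: a cationic closure that is short but open to rearrangement, against a longer radical route that avoids a cation at C3.

Key step: step 7

Remarks on the chemistry: skeletal numbering C1–C12 is used for all compounds, and β is the face of the C10 methyl group. Assumption: the catalyst antipode in step 7 is chosen from the α-C–H···O binding model of enone–oxazaborolidinium complexes; if the sense of induction were the opposite, the catalyst from (S)-α,α-diphenyl-2-pyrrolidinemethanol would be used with no other change.

## Route

Step 1
Reactants: 1 methylglyoxal (40% aqueous solution); 2 methyl 2-(triphenylphosphoranylidene)propanoate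
Product: 3 methyl (E)-2-methyl-4-oxopent-2-enoate
Conditions: CH2Cl2/H2O, 0 °C → rt
Reagents that add atoms: none
Why: Wittig olefination at the aldehyde carbonyl of 1, which is far more electrophilic than the ketone; the stabilised α-methyl ylide should give the (E)-alkene with the ester trans to the acetyl group.

Step 2
Reactants: 4 propane-1,3-diol
Product: 5 3-[(tert-butyldiphenylsilyl)oxy]propan-1-ol
Conditions: NaH (1.0 equiv), THF, 0 °C → rt; t-BuPh2SiCl (1.0 equiv)
Reagents that add atoms: tert-butyl(chloro)diphenylsilane, CC(C)(C)[Si](Cl)(c1ccccc1)c1ccccc1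
Why: Monosilylation of a symmetrical diol through its poorly soluble monosodium alkoxide; the bulky silyl group disfavours a second silylation.

Step 3
Reactants: 5 3-[(tert-butyldiphenylsilyl)oxy]propan-1-ol
Product: 6 3-[(tert-butyldiphenylsilyl)oxy]propanal
Conditions: TEMPO (10 mol%), PhI(OAc)2, CH2Cl2, rt
Reagents that add atoms: none
Why: Nitroxyl-catalysed oxidation of a primary alcohol stops at the aldehyde; the neutral medium avoids β-elimination of the silyloxy group.

Step 4
Reactants: 6 3-[(tert-butyldiphenylsilyl)oxy]propanal
Product: 7 5-[(tert-butyldiphenylsilyl)oxy]pent-1-en-3-ol (racemic)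
Conditions: CH2=CHMgBr, THF, −78 °C; aq NH4Cl
Reagents that add atoms: vinylmagnesium bromide, C=C[Mg]Br
Why: Grignard 1,2-addition to an aldehyde; the new carbinol centre is racemic and is removed in step 5.

Step 5
Reactants: 7 5-[(tert-butyldiphenylsilyl)oxy]pent-1-en-3-ol
Product: 8 5-[(tert-butyldiphenylsilyl)oxy]pent-1-en-3-one
Conditions: 2-iodoxybenzoic acid, DMSO, rt
Reagents that add atoms: none
Why: Oxidation of a secondary allylic alcohol with a hypervalent iodine reagent under non-basic conditions, so that neither conjugate addition to the vinyl ketone nor β-elimination of silanol is triggered.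

Step 6
Reactants: 8 5-[(tert-butyldiphenylsilyl)oxy]pent-1-en-3-one
Product: 9 (Z)-5-[(tert-butyldiphenylsilyl)oxy]-3-[(triisopropylsilyl)oxy]penta-1,3-diene (C6=C7–C8(OSi)=C9–C11)
Conditions: i-Pr3SiOTf, Et3N, CH2Cl2, −78 → 0 °C
Reagents that add atoms: triisopropylsilyl trifluoromethanesulfonate, CC(C)[Si](OS(=O)(=O)C(F)(F)F)(C(C)C)C(C)C
Why: Soft enolisation (silyl triflate/amine) at the only enolisable carbon, C9, gives the cross-conjugated silyl dienol ether. The kinetic enol silane should have C11 trans to the vinyl group, i.e. (Z), the geometry that can reach the s-cis conformation.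

Step 7
Reactants: 3 methyl (E)-2-methyl-4-oxopent-2-enoate; 9 (Z)-5-[(tert-butyldiphenylsilyl)oxy]-3-[(triisopropylsilyl)oxy]penta-1,3-diene
Product: 10 methyl (1R,2S,6R)-6-acetyl-2-{[(tert-butyldiphenylsilyl)oxy]methyl}-1-methyl-3-[(triisopropylsilyl)oxy]cyclohex-3-ene-1-carboxylate (ring B; C5 acetyl β, C9 CH2OSi β, C10 methyl β, C10 ester α, C7=C8 enol ether)
Conditions: (R)-oxazaborolidinium triflimide [from (R)-α,α-diphenyl-2-pyrrolidinemethanol, tri-o-tolylboroxine and Tf2NH] (20 mol%), CH2Cl2, −78 → −40 °C
Reagents that add atoms: none
Why: The N-protonated oxazaborolidine, a chiral boron Lewis acid, should bind the ketone oxygen of 3, which is more basic than the ester, and so enable a concerted but asynchronous [4+2] cycloaddition at low temperature; the closest known reaction type is the oxazaborolidinium-catalysed enantioselective Diels–Alder reaction of 2-silyloxydienes with trisubstituted enones and enoates. The shorter forming bond joins the nucleophilic enol-ether terminus C9 of 9 to C10, the carbon β to the complexed ketone, and the second bond joins C6 to C5, so ring B closes as a six-membered ring by intermolecular union of a four-carbon and a two-carbon unit. C5 and C10 (C4 and C1 trans) follow stereospecifically from the (E)-geometry of 3. C9 follows from the (Z)-geometry of 9 combined with the ketone-endo transition state, which puts C11 cis to the C10 methyl. The absolute configuration is set by the catalyst: in the α-C–H···O binding model an aryl group of the catalyst shields one face of the s-trans enone, and the (R)-catalyst should leave open the C5-Re/C10-Re face that the target needs. Regioselectivity rests on the 2-silyloxy group and on complexation of the ketone, not the ester; endo selectivity rests on secondary overlap with the complexed acetyl group. The triisopropylsilyl enol ether and the silyl ether at O11 are chosen to survive the acidic catalyst, and only the (Z)-diene can react. The enol ether of 10 fixes the later alkene at C7=C8.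

Step 8
Reactants: 10 ring B cycloadduct
Product: 11 as 10 with the C5 acetyl group converted into a but-2-en-2-yl group, C4(CH3)=C3H–C2H3 (E/Z mixture)
Conditions: EtPPh3Br, KN(SiMe3)2, THF, 0 °C → rt
Reagents that add atoms: ethyltriphenylphosphonium bromide, CC[P+](c1ccccc1)(c1ccccc1)c1ccccc1.[Br-]
Why: Wittig olefination of the methyl ketone with a non-stabilised ylide; the hindered, non-enolisable C10 ester and the silyl enol ether should be inert. The alkene geometry is irrelevant because the alkene is hydroborated in step 11.

Step 9
Reactants: 11 ethylidene silyl enol ether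
Product: 12 as 11 with the C8 silyl enol ether replaced by the C7=C8 enol trifluoromethanesulfonate
Conditions: CsF, PhNTf2, DME, rt
Reagents that add atoms: N-phenylbis(trifluoromethanesulfonimide), O=S(=O)(N(c1ccccc1)S(=O)(=O)C(F)(F)F)C(F)(F)F
Why: Fluoride cleaves the enol Si–O bond and the cesium enolate is triflated in situ, a regiospecific conversion of a silyl enol ether into an enol triflate that keeps the C7=C8 position. The alkyl tert-butyldiphenylsilyl ether is much less fluoride-labile than the enol silane, and the ketone that could have enolised was removed in step 8.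

Step 10
Reactants: 12 enol triflate ester
Product: 13 as 12 with the C10 ester reduced to C1H2OH
Conditions: i-Bu2AlH (3 equiv), CH2Cl2, −78 → 0 °C
Reagents that add atoms: none
Why: Hydride reduction of an ester to the primary alcohol; enol triflates tolerate i-Bu2AlH at low temperature.

Step 11
Reactants: 13 primary alcohol
Product: 14 diol, as 13 with the butenyl group converted into C4H(CH3)–C3H(OH)–C2H3 (diastereomer mixture at C3 and C4)
Conditions: BH3·THF, THF, 0 °C → rt; then NaBO3·4H2O, H2O, rt
Reagents that add atoms: sodium perborate tetrahydrate, [Na+].[Na+].O[B-]1(O)OO[B-](O)(O)OO1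
Why: Hydroboration–oxidation of the electron-rich trisubstituted alkene puts boron, then oxygen, on the less substituted C3, while the electron-poor enol triflate should react much more slowly. The C3 and C4 configurations do not matter, since C3 becomes a ketone and C4 an enolate carbon.

Step 12
Reactants: 14 diol
Product: 15 keto aldehyde: C1 formyl on C10 and C4H(CH3)–C3(=O)–C2H3 on C5 (C4 epimer mixture)
Conditions: (COCl)2, DMSO, CH2Cl2, −78 °C; Et3N, −78 → 0 °C
Reagents that add atoms: none
Why: Swern oxidation activates both hydroxyls before base is added, so the primary and the secondary alcohol are oxidised together and no lactol that could be over-oxidised builds up.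

Step 13
Reactants: 15 keto aldehyde
Product: 16 trans-fused bicyclic enone: C1=C2–C3(=O)–C4H(CH3) in ring A (C4 epimers), 10β-methyl, 5α-H, 9β-CH2OSi(t-Bu)Ph2, C7=C8 enol triflate
Conditions: TsOH·H2O (10 mol%), PhMe, 80 °C, 4 Å molecular sieves
Reagents that add atoms: none
Why: Acid-catalysed intramolecular aldol condensation of a 1,5-keto aldehyde: only the C2 enol can reach the non-enolisable C1 aldehyde through a six-membered transition state, and dehydration gives the conjugated enone. The trans ring fusion is inherited from C5 and C10.

Step 14
Reactants: 16 bicyclic enone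
Product: 17 4α-allyl-4β-methyl enone (as 16 with quaternary C4)
Conditions: LiN(i-Pr)2, THF, −78 °C; CH2=CHCH2Br, DMPU, −78 → −20 °C
Reagents that add atoms: allyl bromide, C=CCBr
Why: Kinetic α′-deprotonation (C4–H is the only acidic hydrogen, C10 being quaternary) and C-alkylation of the cross-conjugated dienolate. Allyl bromide should approach C4 anti to the pseudo-axial C10 methyl, from the α-face, leaving the C4 methyl β; this is the usual outcome for 3-keto decalin enolates bearing an angular methyl.

Step 15
Reactants: 17 4α-allyl enone
Product: 18 enone with the 4α-[(E)-4-hydroxy-4-methylpent-2-enyl] side chain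
Conditions: second-generation Hoveyda–Grubbs catalyst (5 mol%), 2-methylbut-3-en-2-ol (10 equiv), CH2Cl2, 40 °C
Reagents that add atoms: 2-methylbut-3-en-2-ol, C=CC(C)(C)O
Why: Olefin cross-metathesis of a terminal alkene with a tertiary allylic alcohol that homodimerises slowly should give the (E)-alkene. The ring enone and the enol triflate are electron-poor, more substituted alkenes and should not take part.

Step 16
Reactants: 18 side-chain enone
Product: 20 1α-hydroxy 3-ketone (as 18 with C1=C2 converted into C1α(OH)–C2H2), via 1α-pinacolboryl ketone 19 (not isolated)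
Conditions: CuCl (5 mol%), DPEphos (5 mol%), NaOt-Bu (10 mol%), B2pin2, MeOH, THF, rt; then NaBO3·4H2O, THF/H2O, rt
Reagents that add atoms: bis(pinacolato)diboron, CC1(C)OB(OC1(C)C)B1OC(C)(C)C(C)(C)O1; sodium perborate tetrahydrate, [Na+].[Na+].O[B-]1(O)OO[B-](O)(O)OO1
Why: Copper-catalysed conjugate borylation of the enone, then oxidation of the C–B bond with retention (a formal β-hydroxylation). The boryl copper species should add to C1 anti to the adjacent axial C10 methyl, i.e. axially from the α-face as in additions to steroidal 1-en-3-ones, which sets the 1α-hydroxyl.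

Step 17
Reactants: 20 1α-hydroxy 3-ketone
Product: 21 bis(triethylsilyl) ether (O1 and side-chain oxygen silylated)
Conditions: Et3SiOTf (2.5 equiv), 2,6-lutidine, CH2Cl2, −78 → 0 °C
Reagents that add atoms: triethylsilyl trifluoromethanesulfonate, CC[Si](CC)(CC)OS(=O)(=O)C(F)(F)F
Why: Silylation of the secondary and the tertiary hydroxyl with a silyl triflate and a hindered base. The O1 ether blocks retro-aldol and elimination, keeps O1 out of step 19 and later shields the α-face of C3.

Step 18
Reactants: 21 bis(triethylsilyl) ether ketone
Product: 22 C3 alcohol (3α/3β mixture)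
Conditions: NaBH4, MeOH/THF, 0 °C
Reagents that add atoms: none
Why: Borohydride reduction of the hindered ketone; an epimer mixture at C3 is acceptable because this centre becomes a planar radical in step 20.

Step 19
Reactants: 22 C3 alcohol
Product: 24 cesium C3 oxalate (O3–C(=O)–CO2Cs), via methyl oxalate 23 (not isolated)
Conditions: ClC(O)CO2Me, Et3N, DMAP (cat.), CH2Cl2, 0 °C; then CsOH·H2O (1.0 equiv), THF/H2O, rt
Reagents that add atoms: methyl chlorooxoacetate, COC(=O)C(Cl)=O; cesium hydroxide, [Cs+].[OH-]
Why: O-acylation with the reactive half acid chloride of oxalic acid, then selective saponification of the activated methyl ester with one equivalent of CsOH, gives the cesium alkyl oxalate that serves as radical precursor. Only O3 is free to react.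

Step 20
Reactants: 24 cesium C3 oxalate
Product: 25 3β-chloride (C7=C8 enol triflate; O1, O11 and side-chain oxygen silylated)
Conditions: Ir[dF(CF3)ppy]2(dtbbpy)PF6 (2 mol%), Cl3CCO2Et, DME/DMF, blue LEDs, 60 °C
Reagents that add atoms: ethyl trichloroacetate, CCOC(=O)C(Cl)(Cl)Cl
Why: Photoredox oxidation of the oxalate and loss of two CO2 should give the secondary C3 radical, which abstracts chlorine from ethyl trichloroacetate (radical deoxychlorination of cesium oxalates, a method suited to hindered secondary centres where SN2 fails and cationic methods rearrange). The α-face of the planar radical is blocked by the 1,3-diaxial 1α-triethylsilyloxy group, so chlorine should arrive from the β-face and give the equatorial 3β-chloride, which is also the more stable epimer.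

Step 21
Reactants: 25 3β-chloride enol triflate
Product: 26 C12 methyl ester (as 25 with C8–OTf replaced by C8–CO2CH3)
Conditions: Pd(OAc)2 (10 mol%), dppf, CO (1 atm), Et3N, MeOH/DMF, 50 °C
Reagents that add atoms: carbon monoxide, [C-]#[O+]; methanol, CO
Why: Oxidative addition of zerovalent palladium into the enol triflate, CO insertion and methanolysis (alkoxycarbonylation) install the C12 ester with the C7=C8 alkene in place. The secondary alkyl chloride and the silyl ethers should be inert.

Step 22
Reactants: 26 tris-silyl ether ester
Product: 27 triol (1α-OH, C11–OH, side-chain tertiary OH)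
Conditions: HF·pyridine, pyridine, THF, 0 °C → rt
Reagents that add atoms: none
Why: Buffered HF·pyridine cleaves the two triethylsilyl ethers and the primary tert-butyldiphenylsilyl ether in one operation without generating a free alkoxide, which disfavours closure of O11 onto the C12 ester.

Step 23
Reactants: 27 triol
Product: 28 methyl (1R,4aR,5S,6S,8S,8aS)-6-chloro-1-formyl-8-hydroxy-5-[(2E)-4-hydroxy-4-methylpent-2-en-1-yl]-5,8a-dimethyl-1,4,4a,5,6,7,8,8a-octahydronaphthalene-2-carboxylate (target)
Conditions: TEMPO (20 mol%), PhI(OAc)2, CH2Cl2, rt
Reagents that add atoms: none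
Why: TEMPO/PhI(OAc)2 oxidises a primary alcohol much faster than the hindered axial secondary or the tertiary alcohol and stops at the aldehyde. The near-neutral medium should preserve the equatorial 9β-formyl centre, and a five-membered lactol between the axial 1α-oxygen and C11 would be highly strained in the trans-decalin.

## Compound list

1 | methylglyoxal | CC(=O)C=O | starting material
2 | methyl 2-(triphenylphosphoranylidene)propanoate | COC(=O)C(C)=P(c1ccccc1)(c1ccccc1)c1ccccc1 | starting material
3 | methyl (E)-2-methyl-4-oxopent-2-enoate | COC(=O)/C(C)=C/C(C)=O | intermediate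
4 | propane-1,3-diol | OCCCO | starting material
5 | 3-[(tert-butyldiphenylsilyl)oxy]propan-1-ol | OCCCO[Si](c1ccccc1)(c1ccccc1)C(C)(C)C | intermediate
6 | 3-[(tert-butyldiphenylsilyl)oxy]propanal | O=CCCO[Si](c1ccccc1)(c1ccccc1)C(C)(C)C | intermediate
7 | 5-[(tert-butyldiphenylsilyl)oxy]pent-1-en-3-ol (racemic) | C=CC(O)CCO[Si](c1ccccc1)(c1ccccc1)C(C)(C)C | intermediate
8 | 5-[(tert-butyldiphenylsilyl)oxy]pent-1-en-3-one | C=CC(=O)CCO[Si](c1ccccc1)(c1ccccc1)C(C)(C)C | intermediate
9 | (Z)-5-[(tert-butyldiphenylsilyl)oxy]-3-[(triisopropylsilyl)oxy]penta-1,3-diene | C=C/C(O[Si](C(C)C)(C(C)C)C(C)C)=C/CO[Si](c1ccccc1)(c1ccccc1)C(C)(C)C | intermediate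
10 | methyl (1R,2S,6R)-6-acetyl-2-{[(tert-butyldiphenylsilyl)oxy]methyl}-1-methyl-3-[(triisopropylsilyl)oxy]cyclohex-3-ene-1-carboxylate | CC(=O)[C@@H]1CC=C(O[Si](C(C)C)(C(C)C)C(C)C)[C@H](CO[Si](c2ccccc2)(c2ccccc2)C(C)(C)C)[C@@]1(C)C(=O)OC | intermediate
11 | ethylidene compound: as 10 with C5 but-2-en-2-yl in place of acetyl (E/Z mixture) | CC=C(C)[C@@H]1CC=C(O[Si](C(C)C)(C(C)C)C(C)C)[C@H](CO[Si](c2ccccc2)(c2ccccc2)C(C)(C)C)[C@@]1(C)C(=O)OC | intermediate
12 | enol triflate ester: as 11 with C7=C8–OSO2CF3 | CC=C(C)[C@@H]1CC=C(OS(=O)(=O)C(F)(F)F)[C@H](CO[Si](c2ccccc2)(c2ccccc2)C(C)(C)C)[C@@]1(C)C(=O)OC | intermediate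
13 | primary alcohol: as 12 with C1H2OH on C10 | CC=C(C)[C@@H]1CC=C(OS(=O)(=O)C(F)(F)F)[C@H](CO[Si](c2ccccc2)(c2ccccc2)C(C)(C)C)[C@@]1(C)CO | intermediate
14 | diol: C1H2OH on C10 and C4H(CH3)–C3H(OH)–C2H3 on C5 (mixture at C3, C4) | CC(O)C(C)[C@@H]1CC=C(OS(=O)(=O)C(F)(F)F)[C@H](CO[Si](c2ccccc2)(c2ccccc2)C(C)(C)C)[C@@]1(C)CO | intermediate
15 | keto aldehyde: C1HO on C10 and C4H(CH3)–C3(=O)–C2H3 on C5 (mixture at C4) | CC(=O)C(C)[C@@H]1CC=C(OS(=O)(=O)C(F)(F)F)[C@H](CO[Si](c2ccccc2)(c2ccccc2)C(C)(C)C)[C@@]1(C)C=O | intermediate
16 | trans-fused bicyclic enone (3-oxo-1-ene, 4-methyl epimers, 10β-methyl, 5α-H, 9β-CH2OSi(t-Bu)Ph2, C7=C8 enol triflate) | O=S(=O)(OC1=CC[C@H]2C(C)C(=O)C=C[C@]2(C)[C@H]1CO[Si](c3ccccc3)(c3ccccc3)C(C)(C)C)C(F)(F)F | intermediate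
17 | 4α-allyl-4β-methyl enone | O=S(=O)(OC1=CC[C@H]2[C@](C)(CC=C)C(=O)C=C[C@]2(C)[C@H]1CO[Si](c3ccccc3)(c3ccccc3)C(C)(C)C)C(F)(F)F | intermediate
18 | enone with 4α-[(E)-4-hydroxy-4-methylpent-2-enyl] side chain | O=S(=O)(OC1=CC[C@H]2[C@](C)(C/C=C/C(C)(C)O)C(=O)C=C[C@]2(C)[C@H]1CO[Si](c3ccccc3)(c3ccccc3)C(C)(C)C)C(F)(F)F | intermediate
19 | 1α-pinacolboryl 3-ketone | O=S(=O)(OC1=CC[C@H]2[C@](C)(C/C=C/C(C)(C)O)C(=O)C[C@H](B3OC(C)(C)C(C)(C)O3)[C@]2(C)[C@H]1CO[Si](c4ccccc4)(c4ccccc4)C(C)(C)C)C(F)(F)F | intermediate
20 | 1α-hydroxy 3-ketone | O=S(=O)(OC1=CC[C@H]2[C@](C)(C/C=C/C(C)(C)O)C(=O)C[C@H](O)[C@]2(C)[C@H]1CO[Si](c3ccccc3)(c3ccccc3)C(C)(C)C)C(F)(F)F | intermediate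
21 | 1α-triethylsilyloxy 3-ketone with triethylsilylated side-chain alcohol | O=S(=O)(OC1=CC[C@H]2[C@](C)(C/C=C/C(C)(C)O[Si](CC)(CC)CC)C(=O)C[C@H](O[Si](CC)(CC)CC)[C@]2(C)[C@H]1CO[Si](c3ccccc3)(c3ccccc3)C(C)(C)C)C(F)(F)F | intermediate
22 | C3 alcohol (3α/3β mixture) | O=S(=O)(OC1=CC[C@H]2[C@](C)(C/C=C/C(C)(C)O[Si](CC)(CC)CC)C(O)C[C@H](O[Si](CC)(CC)CC)[C@]2(C)[C@H]1CO[Si](c3ccccc3)(c3ccccc3)C(C)(C)C)C(F)(F)F | intermediate
23 | C3 methyl oxalate | O=S(=O)(OC1=CC[C@H]2[C@](C)(C/C=C/C(C)(C)O[Si](CC)(CC)CC)C(OC(=O)C(=O)OC)C[C@H](O[Si](CC)(CC)CC)[C@]2(C)[C@H]1CO[Si](c3ccccc3)(c3ccccc3)C(C)(C)C)C(F)(F)F | intermediate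
24 | cesium C3 oxalate | O=S(=O)(OC1=CC[C@H]2[C@](C)(C/C=C/C(C)(C)O[Si](CC)(CC)CC)C(OC(=O)C(=O)[O-])C[C@H](O[Si](CC)(CC)CC)[C@]2(C)[C@H]1CO[Si](c3ccccc3)(c3ccccc3)C(C)(C)C)C(F)(F)F.[Cs+] | intermediate
25 | 3β-chloride enol triflate (tris-silyl ether) | O=S(=O)(OC1=CC[C@H]2[C@](C)(C/C=C/C(C)(C)O[Si](CC)(CC)CC)[C@@H](Cl)C[C@H](O[Si](CC)(CC)CC)[C@]2(C)[C@H]1CO[Si](c3ccccc3)(c3ccccc3)C(C)(C)C)C(F)(F)F | intermediate
26 | C12 methyl ester (tris-silyl ether) | COC(=O)C1=CC[C@H]2[C@](C)(C/C=C/C(C)(C)O[Si](CC)(CC)CC)[C@@H](Cl)C[C@H](O[Si](CC)(CC)CC)[C@]2(C)[C@H]1CO[Si](c3ccccc3)(c3ccccc3)C(C)(C)C | intermediate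
27 | triol (C11 alcohol, 1α-ol, side-chain tertiary alcohol) | COC(=O)C1=CC[C@H]2[C@](C)(C/C=C/C(C)(C)O)[C@@H](Cl)C[C@H](O)[C@]2(C)[C@H]1CO | intermediate
28 | methyl (1R,4aR,5S,6S,8S,8aS)-6-chloro-1-formyl-8-hydroxy-5-[(2E)-4-hydroxy-4-methylpent-2-en-1-yl]-5,8a-dimethyl-1,4,4a,5,6,7,8,8a-octahydronaphthalene-2-carboxylate | COC(=O)C1=CC[C@H]2[C@](C)(C/C=C/C(C)(C)O)[C@@H](Cl)C[C@H](O)[C@]2(C)[C@H]1C=O | target

## Step count and least certain steps

Total step count: 23. Longest linear sequence: 22 steps (4 to 28 through steps 2–23); step 1 is the only branch and joins at step 7.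

Step 7 (key step). What may go wrong: low or reversed facial selectivity, because the methyl group on C10 is cis to the acetyl group and destabilises the s-trans enone geometry on which the binding model rests (allylic 1,3-strain). Competing complexation of the ester would reverse the regiochemistry, and bond formation at the fully substituted C10 may be slow, allowing a stepwise Michael-type pathway. Fallback, from 3 and 9, returning at 10: run the cycloaddition with an achiral acid (Tf2NH, 5 mol%, CH2Cl2, −78 °C, which forms the silyl triflimide as the active Lewis acid). This should give the racemate, that is 10 together with the enantiomer of adduct 10 F1. The two are separated by preparative chromatography on a chiral stationary phase, and 10 enters step 8.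

Step 20. What may go wrong: slow loss of the second CO2 from the secondary alkoxycarbonyl radical, so that 6-exo addition of that radical to the side-chain alkene or chlorine capture at the acyl stage competes; addition of the dichloroester radical to the alkene; incomplete β-face selectivity. Heating favours the decarboxylation. Fallback (ionic, from 21, returning at 25): reduce 21 with LiBH(s-Bu)3, which should attack from the open β-face, to the axial 3α-alcohol F2. Convert it with Tf2O/pyridine into the 3α-trifluoromethanesulfonate F3 and displace with Bu4NCl with inversion to reach 25. Elimination is the expected competitor, which is why this is the fallback and not the main route.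

Step 14. What may go wrong: incomplete formation of the hindered tetrasubstituted enolate, O-alkylation, or incomplete α-face selectivity at the new quaternary centre. Fallback (from 16, returning at 17): O-allylate the potassium dienolate on purpose (KN(SiMe3)2, allyl tosylate, DMPU) to the allyl dienol ether F4 and heat it (PhMe, 110 °C). The Claisen rearrangement should deliver the allyl group to C4 from the same less hindered α-face and give 17.

Step 22. What may go wrong: lactonisation of the freed C11 hydroxyl onto the C12 ester during desilylation or the following oxidation, and ionisation of the tertiary allylic alcohol in acidic fluoride. Fallback (from 25, returning at 28): desilylate at the triflate stage, where no ester is present, to the triol enol triflate F5. Oxidise its primary alcohol (TEMPO, PhI(OAc)2) to the aldehyde enol triflate F6, and carry out the methoxycarbonylation last (Pd(OAc)2, dppf, CO, MeOH, i-Pr2NEt, rt) to reach 28 directly.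

Step 16. What may go wrong: sluggish conjugate borylation at the neopentyl β-carbon C1, or reaction of the boryl copper species with the enol triflate. Fallback (from 18, returning at 20): nucleophilic epoxidation (H2O2, NaOH, MeOH, 0 °C) from the α-face to the 1α,2α-epoxy ketone F7, then reductive opening at C2 with SmI2 (THF/MeOH, −78 °C) to give 20.

## Further compounds

F1 | step 7 | enantiomer of adduct 10 | CC(=O)[C@H]1CC=C(O[Si](C(C)C)(C(C)C)C(C)C)[C@@H](CO[Si](c2ccccc2)(c2ccccc2)C(C)(C)C)[C@]1(C)C(=O)OC
F2 | step 20 | 3α-alcohol (axial C3 hydroxyl; otherwise as 22) | O=S(=O)(OC1=CC[C@H]2[C@](C)(C/C=C/C(C)(C)O[Si](CC)(CC)CC)[C@H](O)C[C@H](O[Si](CC)(CC)CC)[C@]2(C)[C@H]1CO[Si](c3ccccc3)(c3ccccc3)C(C)(C)C)C(F)(F)F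
F3 | step 20 | 3α-trifluoromethanesulfonate | O=S(=O)(OC1=CC[C@H]2[C@](C)(C/C=C/C(C)(C)O[Si](CC)(CC)CC)[C@H](OS(=O)(=O)C(F)(F)F)C[C@H](O[Si](CC)(CC)CC)[C@]2(C)[C@H]1CO[Si](c3ccccc3)(c3ccccc3)C(C)(C)C)C(F)(F)F
F4 | step 14 | allyl dienol ether of 16 (C1=C2–C3(O-allyl)=C4(CH3)) | O=S(=O)(OC1=CC[C@H]2C(C)=C(OCC=C)C=C[C@]2(C)[C@H]1CO[Si](c3ccccc3)(c3ccccc3)C(C)(C)C)C(F)(F)F
F5 | step 22 | triol enol triflate | O=S(=O)(OC1=CC[C@H]2[C@](C)(C/C=C/C(C)(C)O)[C@@H](Cl)C[C@H](O)[C@]2(C)[C@H]1CO)C(F)(F)F
F6 | step 22 | aldehyde enol triflate | O=S(=O)(OC1=CC[C@H]2[C@](C)(C/C=C/C(C)(C)O)[C@@H](Cl)C[C@H](O)[C@]2(C)[C@H]1C=O)C(F)(F)F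
F7 | step 16 | 1α,2α-epoxy 3-ketone | O=S(=O)(OC1=CC[C@H]2[C@](C)(C/C=C/C(C)(C)O)C(=O)[C@@H]3O[C@@H]3[C@]2(C)[C@H]1CO[Si](c4ccccc4)(c4ccccc4)C(C)(C)C)C(F)(F)F
A1 | alternative 1 | methyl (6E)-8-acetoxy-10-chloro-11-hydroxy-7,11-dimethyl-3-oxotetradeca-6,13-dienoate (acyclic chlorohydrin β-keto ester) | O[C@](C)(CC=C)[C@@H](Cl)C[C@H](OC(C)=O)/C(C)=C/CCC(=O)CC(=O)OC
A2 | alternative 1 | trans-decalin β-keto ester (C8 ketone, C9 ester, 1α-acetate, 3β-chloride, C4 allyl) | O=C1CC[C@H]2[C@](C)(CC=C)[C@@H](Cl)C[C@H](OC(C)=O)[C@]2(C)[C@H]1C(=O)OC
A3 | alternative 2 | ring A vinylcyclohexene whose O1 carries the monomethyl acetylenedicarboxylate ester | COC(=O)C#CC(=O)O[C@H]1C[C@@H](O[Si](C)(C)C(C)(C)C)[C@@](C)(CC=C)C(C=C)=C1C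
A4 | alternative 2 | tricyclic lactone with C5=C6 and C8=C9 alkenes | COC(=O)C1=C2C(=O)O[C@H]3C[C@@H](O[Si](C)(C)C(C)(C)C)[C@@](C)(CC=C)C(=CC1)[C@@]23C
A5 | alternative 3 | ring B aldehyde with vinyl and ethoxycarbonylmethyl groups on C4 | O=S(=O)(OC1=CC[C@@H]([C@](C)(CC(=O)OCC)C=C)[C@](C)(C=O)[C@H]1CO[Si](c2ccccc2)(c2ccccc2)C(C)(C)C)C(F)(F)F
A6 | alternative 3 | trans-decalin 1α-ol 3β-chloride enol triflate | O=S(=O)(OC1=CC[C@H]2[C@](C)(CC(=O)OCC)[C@@H](Cl)C[C@H](O)[C@]2(C)[C@H]1CO[Si](c1ccccc1)(c1ccccc1)C(C)(C)C)C(F)(F)F
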